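All runs stem from a simulated flask with constants of no real substance; the scatter is artificial.

The free catalyst is single-handed, so the two mirror-image substrates react with it under two different rate constants. The flask asked about is the ochre run, followed further.

- ochre: left-handed substrate 0.10 M; right-handed substrate 0.10 M; solid reagent 0.30 M; free catalyst 77 µM; racemization catalyst 0.57 mM; the very flask that is asked about, followed so far
- flask: left-handed substrate 0.10 M; solid reagent 0.300 M; free catalyst 77 µM; racemization catalyst 0.57 mM; right-handed substrate 0.10 M; time 2.0 min

ochre run (percent of the left-handed substrate and right-handed substrate together charged)

| time / s | left-handed product / % | right-handed product / % |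
|---|---|---|
| 10.0 | 2.8 | 0.3 |
| 20.0 | 8.7 | 4.9 |
| 30.0 | 10.8 | 3.3 |
| 40.0 | 14.2 | 6.3 |
| 50.0 | 18.9 | 6.5 |
| 60.0 | 21.2 | 5.7 |

(scatter of a reading: 1 percentage point)

* left-handed product and right-handed product together, in percent of the left-handed substrate and right-handed substrate charged together, at 2.0 min
* excess of left-handed product over right-handed product in the product at 2.0 min
* whether the exchange between left-handed substrate and right-handed substrate keeps pace with the reaction: how far the product's excess at 2.0 min gets from its value without exchange to its value with instant exchange (above 80% keeps pace, below 20% hardly takes part, else lags behind)

- free catalyst is single-handed; left-handed substrate and right-handed substrate are mirror images of each other, charged as a racemate, each of them at the stated concentration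
- as a solid, counted per litre of solution: solid reagent
- at the start none of the solid reagent is in solution
- an excess is the difference of the two amounts in percent of their sum
- an excess is below zero if the other one leads

Compare the two product rates at one moment. Both run over the same free catalyst, and the reckoning here takes each as first order in its substrate, so the ratio is:

rate of left-handed product / rate of right-handed product = s · c(left-handed substrate) / c(right-handed substrate)

Now ask how this ratio drifts. Without exchange, left-handed substrate drains faster, the concentration ratio sinks below 1, and the product ratio slides under s. With instant exchange, the two concentrations stay equal and the product ratio stays at s. The ochre run then gives s from its summed readings: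

s = 76.6% / 27.0% = 2.84

This s is the selectivity factor, the ratio of the two rate constants as read from the readings. It carries the scatter of 1 percentage point on each reading.

The last three readings give a ratio of 2.94, and the first three give 2.62. The later ratio is higher, but the first three right-handed readings sum to 8.50%, each with that scatter, so these two ratios do not tell exchange from none. This reckoning therefore takes the instant-exchange value of the excess as an assumption, not as a finding:

excess = (s − 1) / (s + 1) = 47.9%

Since s carries no clock, it gives no yield.

The forecast says y = 50%, excess 50%, and keeps pace. Its excess is somewhat higher than the one reckoned here. On the exchange it notes: “The racemization catalyst is also in large excess over the free catalyst.”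

The flask gives y = 35.0% and excess 45.7%, and the exchange keeps pace, at 99.4% of the way from the 38.2% without exchange. The forecast's y stands 15 points above this, and at 2.00 min the flask holds 94.2% of its catalyst as dormant form.

    left-handed substrate + racemization catalyst ⇌ right-handed substrate + racemization catalyst, rate k1*[racemization catalyst]*[left-handed substrate] forward; the back reaction follows from the equilibrium constant (k = 3300 L mol⁻¹ s⁻¹)
    free catalyst ⇌ dormant form (K = 20.0, k = 0.0360 s⁻¹)
    solid reagent ⇌ partner, rate k3*(cs3 - [partner]) while solid is left; crystals form when [partner] > cs3 (solubility = 0.0980 M, k = 0.0790 s⁻¹)
    partner + free catalyst + right-handed substrate → free catalyst + right-handed product (k = 1600 L² mol⁻² s⁻¹)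
    partner + free catalyst + left-handed substrate → free catalyst + left-handed product (k = 4300 L² mol⁻² s⁻¹)

At 0.299 min, left-handed substrate has a half-life of 0.37 s by the forward exchange step alone, against 1.1 min by its reaction, a factor of 172. At 2.00 min both substrates stand at 32.5%, and the product ratio is 2.68 against s = 2.84. The neighbour charged with 1.9 × 10⁻⁴ M of free catalyst reaches 61.2% at a product ratio of 2.68.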